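**Retrosynthetic overview**
1. Target ⇐ C6=C7 oxonene lactone: the 6-OH/7-exo-methylene unit comes last from the ring alkene (epoxidation, then epoxide → allylic alcohol); the seven-membered lactone comes from acylation of the tertiary C3–OH by a C16 acid (isopropenyl → hydroboration → oxidation).
2. Cyclohexane and tetrahydrofuran ⇐ one intramolecular Diels–Alder reaction (C1–C10, C13–C14) of a C9-bound 2-silyloxydiene onto a C2-bound (E)-enamide held on the oxonene; the resulting C11 ketone takes MeMgBr.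
3. Oxonene ⇐ ring-closing metathesis (C6=C7) of an acyclic diene ether.
4. Diene ether ⇐ key C2–C3 bond by an intermolecular titanium glycolate aldol that joins the C7–C11 ether fragment (C9 from an asymmetric carbonyl methallylation) to acetaldehyde; C3 and C4 follow by chelation-controlled Grignard addition and carbonyl allylation.
5. Ring order: nine-membered oxonene → cyclohexene + tetrahydrofuran (one step) → seven-membered lactone.

Assumption: locants C1–C20 follow eunicellane numbering of the target (C2–O–C9 ether, C3–O–C16 lactone, octanoate on C4); the target is (1S,2S,3S,4R,6S,9S,10R,11R,14R,15R); PMB = 4-methoxybenzyl, TBS = tert-butyldimethylsilyl.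

**Route**

Step 1
Reactants: 1 propane-1,3-diol
Product: 2 3-[(4-methoxybenzyl)oxy]propan-1-ol
Conditions: NaH (1.0 equiv), THF/DMF, 0 °C; PMBCl (1.0 equiv), Bu4NI (cat.), rt; diol in threefold excess
Reagents that add atoms: 4-methoxybenzyl chloride COc1ccc(CCl)cc1
Why: Williamson ether synthesis, with excess diol giving clean mono-protection of the future C11 oxygen.

Step 2
Reactants: 2 3-[(4-methoxybenzyl)oxy]propan-1-ol
Product: 3 3-[(4-methoxybenzyl)oxy]propanal
Conditions: TEMPO (10 mol%), PhI(OAc)2 (1.1 equiv), CH2Cl2, rt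
Reagents that add atoms: none
Why: TEMPO/oxoammonium oxidation stops cleanly at the aldehyde and leaves the PMB ether untouched.

Step 3
Reactants: 3 3-[(4-methoxybenzyl)oxy]propanal
Product: 4 (3S)-1-[(4-methoxybenzyl)oxy]-5-methylhex-5-en-3-ol
Conditions: (S)-BINOL (20 mol%), Ti(OiPr)4 (10 mol%), 4 Å MS, CH2Cl2, −20 °C, CH2=C(CH3)CH2SnBu3 (1.2 equiv), 72 h; aq. NaHCO3
Reagents that add atoms: tributyl(2-methylallyl)stannane C=C(C)C[Sn](CCCC)(CCCC)CCCC
Why: Keck asymmetric carbonyl allylation; the (S)-BINOL–titanium Lewis acid directs methallyl transfer to one aldehyde face and sets C9 as S (the same facial sense that gives (S)-alcohols from other alkoxy aldehydes).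

Step 4
Reactants: 4 (3S)-homoallylic alcohol; 5 bromoacetic acid
Product: 6 2-{[(3S)-1-[(4-methoxybenzyl)oxy]-5-methylhex-5-en-3-yl]oxy}acetic acid
Conditions: NaH (3 equiv), THF, 0 °C to rt; then aq. HCl
Reagents that add atoms: none
Why: Williamson etherification of the sodium alkoxide with sodium bromoacetate installs the C2–O–C9 ether without touching C9.

Step 5
Reactants: 6 glycolic acid ether; 7 (4R)-4-benzyl-1,3-oxazolidine-2-thione
Product: 8 N-glycolyl oxazolidinethione (4R)-4-benzyl-3-(2-{[(3S)-1-[(4-methoxybenzyl)oxy]-5-methylhex-5-en-3-yl]oxy}acetyl)-1,3-oxazolidine-2-thione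
Conditions: DCC (1.2 equiv), DMAP (0.1 equiv), CH2Cl2, 0 °C to rt
Reagents that add atoms: none
Why: Carbodiimide-mediated N-acylation attaches the chiral auxiliary needed for the glycolate aldol.

Step 6
Reactants: 8 N-glycolyl oxazolidinethione; 9 acetaldehyde
Product: 10 syn-aldol adduct (4R)-4-benzyl-3-[(2R,3S)-3-hydroxy-2-{[(3S)-1-[(4-methoxybenzyl)oxy]-5-methylhex-5-en-3-yl]oxy}butanoyl]-1,3-oxazolidine-2-thione
Conditions: TiCl4 (1.05 equiv), iPr2NEt (1.1 equiv), CH2Cl2, −78 °C; NMP (1.0 equiv); CH3CHO (2 equiv), −78 to −40 °C; aq. NH4Cl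
Reagents that add atoms: none
Why: Crimmins titanium-enolate syn-glycolate aldol (intermolecular, key C2–C3 bond joining the C7–C11 ether fragment to the C3/C18 unit); the Z-enolate reacts through a Zimmerman–Traxler chair on the face away from the benzyl group of the (4R)-auxiliary, which fixes C2 (the C3 carbinol is oxidised later).

Step 7
Reactants: 10 syn-aldol adduct
Product: 11 (2S,3S)-2-{[(3S)-1-[(4-methoxybenzyl)oxy]-5-methylhex-5-en-3-yl]oxy}butane-1,3-diol
Conditions: NaBH4 (4 equiv), THF/H2O (4:1), 0 °C to rt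
Reagents that add atoms: none
Why: Hydride reduction of the activated N-acyl thione releases the auxiliary and gives the C1 primary alcohol without epimerising C2.

Step 8
Reactants: 11 1,3-diol
Product: 12 (2S,3S)-4-[(tert-butyldimethylsilyl)oxy]-3-{[(3S)-1-[(4-methoxybenzyl)oxy]-5-methylhex-5-en-3-yl]oxy}butan-2-ol
Conditions: TBSCl (1.05 equiv), imidazole, CH2Cl2, 0 °C
Reagents that add atoms: tert-butyldimethylsilyl chloride CC(C)(C)[Si](C)(C)Cl
Why: Silylation is selective for the primary C1 hydroxyl, and a silyl ether is a poor β-leaving group and a non-chelating neighbour for the next two steps.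

Step 9
Reactants: 12 secondary alcohol
Product: 13 (3S)-4-[(tert-butyldimethylsilyl)oxy]-3-{[(3S)-1-[(4-methoxybenzyl)oxy]-5-methylhex-5-en-3-yl]oxy}butan-2-one
Conditions: Dess–Martin periodinane (1.3 equiv), NaHCO3, CH2Cl2, 0 °C to rt
Reagents that add atoms: none
Why: Dess–Martin oxidation under buffered, non-basic conditions gives the α-alkoxy methyl ketone without epimerising C2.

Step 10
Reactants: 13 α-alkoxy methyl ketone
Product: 14 (2R,3S)-4-[(tert-butyldimethylsilyl)oxy]-1-[dimethyl(propan-2-yloxy)silyl]-2-methyl-3-{[(3S)-1-[(4-methoxybenzyl)oxy]-5-methylhex-5-en-3-yl]oxy}butan-2-ol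
Conditions: (iPrO)Me2SiCH2MgCl (2 equiv), THF, −78 to 0 °C; aq. NH4Cl
Reagents that add atoms: [dimethyl(propan-2-yloxy)silyl]methylmagnesium chloride CC(C)O[Si](C)(C)C[Mg]Cl
Why: Chelation-controlled (Cram chelate) Grignard addition; magnesium bridges the ketone and the C2 ether oxygen and the nucleophile adds anti to the C1 branch, setting the C3 tertiary carbinol, with the silylmethyl group serving as a masked hydroxymethyl (C4).

Step 11
Reactants: 14 β-hydroxysilane
Product: 15 (2S,3S)-4-[(tert-butyldimethylsilyl)oxy]-2-methyl-3-{[(3S)-1-[(4-methoxybenzyl)oxy]-5-methylhex-5-en-3-yl]oxy}butane-1,2-diol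
Conditions: 30% H2O2, KHCO3, THF/MeOH (1:1), 40 °C (no fluoride)
Reagents that add atoms: hydrogen peroxide OO
Why: Tamao–Fleming oxidation turns the C–Si bond of the alkoxysilane into C–OH; fluoride-free conditions spare the primary TBS ether and the alkene.

Step 12
Reactants: 15 1,2-diol
Product: 16 (2R,3S)-4-[(tert-butyldimethylsilyl)oxy]-2-hydroxy-2-methyl-3-{[(3S)-1-[(4-methoxybenzyl)oxy]-5-methylhex-5-en-3-yl]oxy}butanal
Conditions: SO3·pyridine (3 equiv), DMSO, iPr2NEt, CH2Cl2, 0 °C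
Reagents that add atoms: none
Why: Parikh–Doering oxidation converts only the primary alcohol (the tertiary one cannot oxidise) and avoids glycol cleavage; the α-carbon is quaternary so the aldehyde cannot epimerise.

Step 13
Reactants: 16 α-hydroxy aldehyde
Product: 17 (2S,3S,4R)-1-[(tert-butyldimethylsilyl)oxy]-3-methyl-2-{[(3S)-1-[(4-methoxybenzyl)oxy]-5-methylhex-5-en-3-yl]oxy}hept-6-ene-3,4-diol
Conditions: In powder (1.5 equiv), allyl bromide (2 equiv), THF/H2O (1:1), rt
Reagents that add atoms: allyl bromide C=CCBr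
Why: Barbier-type carbonyl allylation in water; the free α-hydroxyl and the aldehyde chelate indium and allyl adds anti to the larger C2 branch, giving the 3,4-syn diol and hence C4.

Step 14
Reactants: 17 3,4-diol
Product: 18 tris-TBS ether (2S,3R,4R)-1,3,4-tris[(tert-butyldimethylsilyl)oxy]-3-methyl-2-{[(3S)-1-[(4-methoxybenzyl)oxy]-5-methylhex-5-en-3-yl]oxy}hept-6-ene
Conditions: TBSOTf (3 equiv), 2,6-lutidine (5 equiv), CH2Cl2, 0 °C to rt
Reagents that add atoms: tert-butyldimethylsilyl trifluoromethanesulfonate CC(C)(C)[Si](C)(C)OS(=O)(=O)C(F)(F)F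
Why: The silyl triflate protects both the hindered secondary and the tertiary hydroxyl for the organometallic steps ahead.

Step 15
Reactants: 18 acyclic diene
Product: 19 oxonene (2S,3R,4R,6Z,9S)-3,4-bis[(tert-butyldimethylsilyl)oxy]-2-{[(tert-butyldimethylsilyl)oxy]methyl}-9-{2-[(4-methoxybenzyl)oxy]ethyl}-3,7-dimethyl-2,3,4,5,8,9-hexahydrooxonine
Conditions: second-generation Grubbs catalyst RuCl2(=CHPh)(PCy3)(H2IMes) (7 mol%), CH2Cl2 (2 mM), 40 °C
Reagents that add atoms: none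
Why: Ring-closing metathesis; the gauche-disposed ether oxygens pre-organise the chain and the nine-membered ring forms with the Z-trisubstituted C6=C7 alkene.

Step 16
Reactants: 19 oxonene
Product: 20 C1 alcohol [(2S,3R,4R,6Z,9S)-3,4-bis[(tert-butyldimethylsilyl)oxy]-9-{2-[(4-methoxybenzyl)oxy]ethyl}-3,7-dimethyl-2,3,4,5,8,9-hexahydrooxonin-2-yl]methanol
Conditions: HF·pyridine, pyridine, THF, 0 °C
Reagents that add atoms: none
Why: Buffered fluoride desilylation cleaves the unhindered primary TBS ether much faster than the hindered secondary and tertiary ones.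

Step 17
Reactants: 20 C1 alcohol
Product: 21 C1 aldehyde (2R,3R,4R,6Z,9S)-3,4-bis[(tert-butyldimethylsilyl)oxy]-9-{2-[(4-methoxybenzyl)oxy]ethyl}-3,7-dimethyl-2,3,4,5,8,9-hexahydrooxonine-2-carbaldehyde
Conditions: Dess–Martin periodinane, NaHCO3, CH2Cl2, 0 °C; used crude
Reagents that add atoms: none
Why: Dess–Martin oxidation under buffered conditions avoids epimerising the α-alkoxy aldehyde at C2.

Step 18
Reactants: 21 C1 aldehyde
Product: 22 (E)-enamide (2E)-3-[(2S,3R,4R,6Z,9S)-3,4-bis[(tert-butyldimethylsilyl)oxy]-9-{2-[(4-methoxybenzyl)oxy]ethyl}-3,7-dimethyl-2,3,4,5,8,9-hexahydrooxonin-2-yl]-N-methoxy-N-methylprop-2-enamide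
Conditions: Ph3P=CHC(O)N(OMe)Me (2 equiv), CH2Cl2, rt
Reagents that add atoms: N-methoxy-N-methyl-2-(triphenylphosphoranylidene)acetamide CON(C)C(=O)C=P(c1ccccc1)(c1ccccc1)c1ccccc1
Why: Wittig olefination with a stabilised ylide is E-selective and installs the C1=C14 dienophile with a C15 carbonyl that later survives Grignard and enol-silylation steps.

Step 19
Reactants: 22 (E)-enamide
Product: 23 C11 primary alcohol (PMB removed)
Conditions: DDQ (1.3 equiv), CH2Cl2/pH 7 buffer (10:1), 0 °C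
Reagents that add atoms: none
Why: Oxidative PMB cleavage (hydride abstraction, then hydrolysis of the oxocarbenium ion) leaves silyl ethers, the enamide and the alkene intact.

Step 20
Reactants: 23 C11 alcohol
Product: 24 C11 aldehyde
Conditions: Dess–Martin periodinane, NaHCO3, CH2Cl2, 0 °C
Reagents that add atoms: none
Why: Dess–Martin oxidation gives the β-alkoxy aldehyde without base-induced β-elimination.

Step 21
Reactants: 24 C11 aldehyde
Product: 25 allylic alcohol (C11 carbinol, both epimers)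
Conditions: CH2=CHMgBr (1.5 equiv), THF, −78 °C; aq. NH4Cl
Reagents that add atoms: vinylmagnesium bromide C=C[Mg]Br
Why: Grignard 1,2-addition is far faster to the aldehyde than to the α,β-unsaturated Weinreb amide at −78 °C, and the new carbinol centre is removed in the next step.

Step 22
Reactants: 25 allylic alcohol
Product: 26 vinyl ketone (C10H2–C11(=O)–CH=CH2)
Conditions: Dess–Martin periodinane, NaHCO3, CH2Cl2, 0 °C; used at once
Reagents that add atoms: none
Why: Dess–Martin oxidation gives the enolisable vinyl ketone that is the diene precursor.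

Step 23
Reactants: 26 vinyl ketone
Product: 28 Diels–Alder adduct (C11 TBS enol ether; C14 Weinreb amide), via silyl dienol ether 27 (not isolated)
Conditions: TBSOTf (1.5 equiv), Et3N (3 equiv), CH2Cl2, −78 to 0 °C; then toluene, 80 °C
Reagents that add atoms: tert-butyldimethylsilyl trifluoromethanesulfonate CC(C)(C)[Si](C)(C)OS(=O)(=O)C(F)(F)F
Why: Soft enolisation gives the (Z)-2-silyloxydiene (only C10 is enolisable), which undergoes an intramolecular Diels–Alder reaction; the cis-2,9-disubstituted oxonene tether forces the cis-fused adduct with H-1/H-2 and H-9/H-10 trans, and the E-dienophile places C15 trans to C2, so C1, C10 and C14 are set together.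

Step 24
Reactants: 28 Diels–Alder adduct
Product: 29 C11 ketone 3,4-diol (Weinreb amide retained)
Conditions: 48% aq. HF, MeCN, 0 °C to rt
Reagents that add atoms: none
Why: Acidic fluoride desilylation hydrolyses the silyl enol ether to the C11 ketone and removes both hindered TBS ethers without base, so C10 is not epimerised.

Step 25
Reactants: 29 keto diol
Product: 30 C11 tertiary alcohol with C15 methyl ketone
Conditions: MeMgBr (8 equiv), anhydrous CeCl3 (8 equiv), THF, −78 to 0 °C; aq. NH4Cl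
Reagents that add atoms: methylmagnesium bromide C[Mg]Br
Why: Organocerium 1,2-addition; methyl attacks the C11 ketone axially on the face away from the axial C10–C9 bond (11-OH cis to C9), while the Weinreb amide stops at the methyl ketone through its chelated tetrahedral intermediate.

Step 26
Reactants: 30 methyl ketone
Product: 31 isopropenyl triol (C15(=CH2)CH3)
Conditions: Ph3PCH3Br (8 equiv), KOtBu (7.5 equiv), THF, 0 °C to rt
Reagents that add atoms: methyltriphenylphosphonium bromide C[P+](c1ccccc1)(c1ccccc1)c1ccccc1.[Br-]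
Why: Wittig methylenation with excess ylide tolerates the free hydroxyls, and the trans-diequatorial C14 centre is the stable epimer.

Step 27
Reactants: 31 isopropenyl triol
Product: 32 C4 octanoate
Conditions: n-C7H15COCl (1.2 equiv), pyridine, DMAP (cat.), CH2Cl2, 0 °C
Reagents that add atoms: octanoyl chloride CCCCCCCC(Cl)=O
Why: Acylation reaches only the secondary C4 hydroxyl because the C3 and C11 hydroxyls are tertiary.

Step 28
Reactants: 32 C4 octanoate
Product: 33 C16 primary alcohol (15R)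
Conditions: 9-BBN (4 equiv), THF, 0 °C to rt; then pH 7 buffer, 30% H2O2, 0 °C
Reagents that add atoms: hydrogen peroxide OO
Why: Hydroboration–oxidation; 9-BBN reacts only with the 1,1-disubstituted alkene and adds anti to the C1 branch of the allylic C14 centre in the H-eclipsed (allylic-strain-minimised) conformer, which sets C15.

Step 29
Reactants: 33 C16 alcohol
Product: 34 C16 carboxylic acid
Conditions: TEMPO (0.3 equiv), PhI(OAc)2 (2.5 equiv), MeCN/H2O (1:1), rt
Reagents that add atoms: water O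
Why: TEMPO/oxoammonium oxidation in water takes the primary alcohol to the acid under near-neutral conditions that leave C15, the ester and the alkene alone.

Step 30
Reactants: 34 seco acid
Product: 35 seven-membered lactone (C16–O–C3)
Conditions: 2-methyl-6-nitrobenzoic anhydride (1.5 equiv), DMAP (3 equiv), CH2Cl2 (2 mM), rt, slow addition
Reagents that add atoms: none
Why: Shiina mixed-anhydride lactonisation; the rigid tetracycle holds the C16 carboxyl next to the tertiary C3 hydroxyl, and the trans-1,4-disposed C11 hydroxyl cannot reach it.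

Step 31
Reactants: 35 lactone
Product: 36 cis-6,7-epoxide
Conditions: mCPBA (1.2 equiv), NaHCO3, CH2Cl2, 0 °C
Reagents that add atoms: 3-chloroperoxybenzoic acid O=C(OO)c1cccc(Cl)c1
Why: Prilezhaev epoxidation of the only alkene from the exposed outer face of the Z-oxonene places oxygen on C6 with the configuration of the target.

Step 32
Reactants: 36 epoxide
Product: 37 target
Conditions: Cp2TiCl2 (2.5 equiv), Mn dust (8 equiv), THF, rt (Cp2TiCl, trivalent titanium, formed in the flask); aq. NaH2PO4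
Reagents that add atoms: none
Why: Titanocene-mediated radical epoxide opening (Nugent–RajanBabu type); C7–O homolysis gives the tertiary C7 radical, loss of a methyl hydrogen gives the exocyclic alkene, and the C6–O bond and its configuration are retained under conditions that spare the esters.

**Compound list**

1 | propane-1,3-diol | OCCCO | starting material
2 | 3-[(4-methoxybenzyl)oxy]propan-1-ol | COc1ccc(COCCCO)cc1 | intermediate
3 | 3-[(4-methoxybenzyl)oxy]propanal | COc1ccc(COCCC=O)cc1 | intermediate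
4 | (3S)-1-[(4-methoxybenzyl)oxy]-5-methylhex-5-en-3-ol | C=C(C)C[C@H](O)CCOCc1ccc(OC)cc1 | intermediate
5 | bromoacetic acid | OC(=O)CBr | starting material
6 | 2-{[(3S)-1-[(4-methoxybenzyl)oxy]-5-methylhex-5-en-3-yl]oxy}acetic acid | C=C(C)C[C@H](OCC(=O)O)CCOCc1ccc(OC)cc1 | intermediate
7 | (4R)-4-benzyl-1,3-oxazolidine-2-thione | S=C1N[C@H](Cc2ccccc2)CO1 | starting material
8 | (4R)-4-benzyl-3-(2-{[(3S)-1-[(4-methoxybenzyl)oxy]-5-methylhex-5-en-3-yl]oxy}acetyl)-1,3-oxazolidine-2-thione | C=C(C)C[C@H](OCC(=O)N1[C@H](Cc2ccccc2)COC1=S)CCOCc1ccc(OC)cc1 | intermediate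
9 | acetaldehyde | CC=O | starting material
10 | (4R)-4-benzyl-3-[(2R,3S)-3-hydroxy-2-{[(3S)-1-[(4-methoxybenzyl)oxy]-5-methylhex-5-en-3-yl]oxy}butanoyl]-1,3-oxazolidine-2-thione | C=C(C)C[C@H](O[C@H]([C@H](C)O)C(=O)N1[C@H](Cc2ccccc2)COC1=S)CCOCc1ccc(OC)cc1 | intermediate
11 | (2S,3S)-2-{[(3S)-1-[(4-methoxybenzyl)oxy]-5-methylhex-5-en-3-yl]oxy}butane-1,3-diol | C=C(C)C[C@H](O[C@H]([C@H](C)O)CO)CCOCc1ccc(OC)cc1 | intermediate
12 | (2S,3S)-4-[(tert-butyldimethylsilyl)oxy]-3-{[(3S)-1-[(4-methoxybenzyl)oxy]-5-methylhex-5-en-3-yl]oxy}butan-2-ol | C=C(C)C[C@H](O[C@H]([C@H](C)O)CO[Si](C)(C)C(C)(C)C)CCOCc1ccc(OC)cc1 | intermediate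
13 | (3S)-4-[(tert-butyldimethylsilyl)oxy]-3-{[(3S)-1-[(4-methoxybenzyl)oxy]-5-methylhex-5-en-3-yl]oxy}butan-2-one | C=C(C)C[C@H](O[C@H](C(C)=O)CO[Si](C)(C)C(C)(C)C)CCOCc1ccc(OC)cc1 | intermediate
14 | (2R,3S)-4-[(tert-butyldimethylsilyl)oxy]-1-[dimethyl(propan-2-yloxy)silyl]-2-methyl-3-{[(3S)-1-[(4-methoxybenzyl)oxy]-5-methylhex-5-en-3-yl]oxy}butan-2-ol | C=C(C)C[C@H](O[C@H]([C@@](C)(O)C[Si](C)(C)OC(C)C)CO[Si](C)(C)C(C)(C)C)CCOCc1ccc(OC)cc1 | intermediate
15 | (2S,3S)-4-[(tert-butyldimethylsilyl)oxy]-2-methyl-3-{[(3S)-1-[(4-methoxybenzyl)oxy]-5-methylhex-5-en-3-yl]oxy}butane-1,2-diol | C=C(C)C[C@H](O[C@H]([C@@](C)(O)CO)CO[Si](C)(C)C(C)(C)C)CCOCc1ccc(OC)cc1 | intermediate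
16 | (2R,3S)-4-[(tert-butyldimethylsilyl)oxy]-2-hydroxy-2-methyl-3-{[(3S)-1-[(4-methoxybenzyl)oxy]-5-methylhex-5-en-3-yl]oxy}butanal | C=C(C)C[C@H](O[C@H]([C@@](C)(O)C=O)CO[Si](C)(C)C(C)(C)C)CCOCc1ccc(OC)cc1 | intermediate
17 | (2S,3S,4R)-1-[(tert-butyldimethylsilyl)oxy]-3-methyl-2-{[(3S)-1-[(4-methoxybenzyl)oxy]-5-methylhex-5-en-3-yl]oxy}hept-6-ene-3,4-diol | C=C(C)C[C@H](O[C@H]([C@@](C)(O)[C@H](O)CC=C)CO[Si](C)(C)C(C)(C)C)CCOCc1ccc(OC)cc1 | intermediate
18 | (2S,3R,4R)-1,3,4-tris[(tert-butyldimethylsilyl)oxy]-3-methyl-2-{[(3S)-1-[(4-methoxybenzyl)oxy]-5-methylhex-5-en-3-yl]oxy}hept-6-ene | C=C(C)C[C@H](O[C@H]([C@@](C)(O[Si](C)(C)C(C)(C)C)[C@H](O[Si](C)(C)C(C)(C)C)CC=C)CO[Si](C)(C)C(C)(C)C)CCOCc1ccc(OC)cc1 | intermediate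
19 | (2S,3R,4R,6Z,9S)-3,4-bis[(tert-butyldimethylsilyl)oxy]-2-{[(tert-butyldimethylsilyl)oxy]methyl}-9-{2-[(4-methoxybenzyl)oxy]ethyl}-3,7-dimethyl-2,3,4,5,8,9-hexahydrooxonine | C/C1=C/C[C@@H](O[Si](C)(C)C(C)(C)C)[C@](C)(O[Si](C)(C)C(C)(C)C)[C@H](CO[Si](C)(C)C(C)(C)C)O[C@H](CCOCc2ccc(OC)cc2)C1 | intermediate
20 | [(2S,3R,4R,6Z,9S)-3,4-bis[(tert-butyldimethylsilyl)oxy]-9-{2-[(4-methoxybenzyl)oxy]ethyl}-3,7-dimethyl-2,3,4,5,8,9-hexahydrooxonin-2-yl]methanol | C/C1=C/C[C@@H](O[Si](C)(C)C(C)(C)C)[C@](C)(O[Si](C)(C)C(C)(C)C)[C@H](CO)O[C@H](CCOCc2ccc(OC)cc2)C1 | intermediate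
21 | (2R,3R,4R,6Z,9S)-3,4-bis[(tert-butyldimethylsilyl)oxy]-9-{2-[(4-methoxybenzyl)oxy]ethyl}-3,7-dimethyl-2,3,4,5,8,9-hexahydrooxonine-2-carbaldehyde | C/C1=C/C[C@@H](O[Si](C)(C)C(C)(C)C)[C@](C)(O[Si](C)(C)C(C)(C)C)[C@H](C=O)O[C@H](CCOCc2ccc(OC)cc2)C1 | intermediate
22 | (2E)-3-[(2S,3R,4R,6Z,9S)-3,4-bis[(tert-butyldimethylsilyl)oxy]-9-{2-[(4-methoxybenzyl)oxy]ethyl}-3,7-dimethyl-2,3,4,5,8,9-hexahydrooxonin-2-yl]-N-methoxy-N-methylprop-2-enamide | C/C1=C/C[C@@H](O[Si](C)(C)C(C)(C)C)[C@](C)(O[Si](C)(C)C(C)(C)C)[C@H](/C=C/C(=O)N(C)OC)O[C@H](CCOCc2ccc(OC)cc2)C1 | intermediate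
23 | (2E)-3-[(2S,3R,4R,6Z,9S)-3,4-bis[(tert-butyldimethylsilyl)oxy]-9-(2-hydroxyethyl)-3,7-dimethyl-2,3,4,5,8,9-hexahydrooxonin-2-yl]-N-methoxy-N-methylprop-2-enamide | C/C1=C/C[C@@H](O[Si](C)(C)C(C)(C)C)[C@](C)(O[Si](C)(C)C(C)(C)C)[C@H](/C=C/C(=O)N(C)OC)O[C@H](CCO)C1 | intermediate
24 | (2E)-3-[(2S,3R,4R,6Z,9S)-3,4-bis[(tert-butyldimethylsilyl)oxy]-3,7-dimethyl-9-(2-oxoethyl)-2,3,4,5,8,9-hexahydrooxonin-2-yl]-N-methoxy-N-methylprop-2-enamide | C/C1=C/C[C@@H](O[Si](C)(C)C(C)(C)C)[C@](C)(O[Si](C)(C)C(C)(C)C)[C@H](/C=C/C(=O)N(C)OC)O[C@H](CC=O)C1 | intermediate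
25 | (2E)-3-[(2S,3R,4R,6Z,9S)-3,4-bis[(tert-butyldimethylsilyl)oxy]-9-(2-hydroxybut-3-en-1-yl)-3,7-dimethyl-2,3,4,5,8,9-hexahydrooxonin-2-yl]-N-methoxy-N-methylprop-2-enamide (both carbinol epimers) | C/C1=C/C[C@@H](O[Si](C)(C)C(C)(C)C)[C@](C)(O[Si](C)(C)C(C)(C)C)[C@H](/C=C/C(=O)N(C)OC)O[C@H](CC(O)C=C)C1 | intermediate
26 | (2E)-3-[(2S,3R,4R,6Z,9S)-3,4-bis[(tert-butyldimethylsilyl)oxy]-3,7-dimethyl-9-(2-oxobut-3-en-1-yl)-2,3,4,5,8,9-hexahydrooxonin-2-yl]-N-methoxy-N-methylprop-2-enamide | C/C1=C/C[C@@H](O[Si](C)(C)C(C)(C)C)[C@](C)(O[Si](C)(C)C(C)(C)C)[C@H](/C=C/C(=O)N(C)OC)O[C@H](CC(=O)C=C)C1 | intermediate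
27 | silyl dienol ether (not isolated): as 26 but with the C9 side chain (1Z)-2-[(tert-butyldimethylsilyl)oxy]buta-1,3-dien-1-yl | C/C1=C/C[C@@H](O[Si](C)(C)C(C)(C)C)[C@](C)(O[Si](C)(C)C(C)(C)C)[C@H](/C=C/C(=O)N(C)OC)O[C@H](/C=C(\O[Si](C)(C)C(C)(C)C)C=C)C1 | intermediate
28 | Diels–Alder adduct: (6Z)-oxonene bridging C2/C9 of a cis-fused hexahydroisobenzofuran; 3,4-bis-OTBS, 11-OTBS enol ether (C11=C12), C14 N-methoxy-N-methylcarboxamide; H-1/H-10 cis, H-1/H-2 and H-9/H-10 trans, H-14 trans to H-1 | C/C1=C/C[C@@H](O[Si](C)(C)C(C)(C)C)[C@](C)(O[Si](C)(C)C(C)(C)C)[C@H]2O[C@@H](C1)[C@@H]1C(O[Si](C)(C)C(C)(C)C)=CC[C@@H](C(=O)N(C)OC)[C@@H]12 | intermediate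
29 | 11-oxo 3,4-diol: as 28 with C11 ketone, free 3-OH and 4-OH, C14 Weinreb amide | C/C1=C/C[C@@H](O)[C@](C)(O)[C@H]2O[C@@H](C1)[C@@H]1C(=O)CC[C@@H](C(=O)N(C)OC)[C@@H]12 | intermediate
30 | 3,4,11-triol with C14 acetyl group (11R: 11-OH cis to C9, 11-Me cis to H-10) | C/C1=C/C[C@@H](O)[C@](C)(O)[C@H]2O[C@@H](C1)[C@@H]1[C@](C)(O)CC[C@@H](C(C)=O)[C@@H]12 | intermediate
31 | 3,4,11-triol with C14 isopropenyl group | C/C1=C/C[C@@H](O)[C@](C)(O)[C@H]2O[C@@H](C1)[C@@H]1[C@](C)(O)CC[C@@H](C(C)=C)[C@@H]12 | intermediate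
32 | 4-O-octanoyl 3,11-diol with C14 isopropenyl group | C/C1=C/C[C@@H](OC(=O)CCCCCCC)[C@](C)(O)[C@H]2O[C@@H](C1)[C@@H]1[C@](C)(O)CC[C@@H](C(C)=C)[C@@H]12 | intermediate
33 | 4-O-octanoyl 3,11,16-triol (15R; C14 bears CH(CH3)CH2OH) | C/C1=C/C[C@@H](OC(=O)CCCCCCC)[C@](C)(O)[C@H]2O[C@@H](C1)[C@@H]1[C@](C)(O)CC[C@@H]([C@@H](C)CO)[C@@H]12 | intermediate
34 | 4-O-octanoyl 3,11-dihydroxy C16 acid (15R) | C/C1=C/C[C@@H](OC(=O)CCCCCCC)[C@](C)(O)[C@H]2O[C@@H](C1)[C@@H]1[C@](C)(O)CC[C@@H]([C@@H](C)C(=O)O)[C@@H]12 | intermediate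
35 | 6,7-didehydro lactone: target skeleton with C6=C7 (Z, 7-methyl) in place of 6-OH/7-methylene | C/C1=C/C[C@@H](OC(=O)CCCCCCC)[C@](C)(O3)[C@H]2O[C@@H](C1)[C@@H]1[C@](C)(O)CC[C@@H]([C@@H](C)C3=O)[C@@H]12 | intermediate
36 | cis-6,7-epoxide of 35 (epoxide oxygen on the face of the future 6-OH) | C[C@@]12O[C@H]2C[C@@H](OC(=O)CCCCCCC)[C@](C)(O3)[C@H]4O[C@@H](C1)[C@@H]1[C@](C)(O)CC[C@@H]([C@@H](C)C3=O)[C@@H]14 | intermediate
37 | target | C=C1C[C@@H]2O[C@H]3[C@H]4[C@@H](CC[C@@](C)(O)[C@H]42)[C@@H](C)C(=O)O[C@@]3(C)[C@H](OC(=O)CCCCCCC)C[C@@H]1O | target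

**Step count and risks**

Total steps: 32. Longest linear sequence: 32 steps, from propane-1,3-diol (1) to 37; the route is fully linear.

The three steps most likely to fail:

Step 28 (hydroboration, C15). The C15 configuration rests on acyclic allylic-strain control next to C14, so the ratio may be low or reversed. The fallback sets C15 by hydrogenation on the closed lactone ring instead; it sets out from methyl ketone 30 and comes back at lactone 35. Condensation of 30 with 2,4,6-triisopropylbenzenesulfonohydrazide gives the trisylhydrazone F1. A Shapiro reaction (excess n-BuLi, THF/TMEDA, −78 to 0 °C) with CO2 quench of the vinyllithium gives the 2-substituted acrylic acid F2. Octanoyl chloride/pyridine acylates only the secondary C4 hydroxyl to give the octanoate acid F3. 2-Methyl-6-nitrobenzoic anhydride/DMAP then closes the α-methylene lactone F4, which has no stereocentre next to the activated carboxyl. Finally H2 with RhCl(PPh3)3 reduces only the exocyclic conjugated alkene, with hydrogen expected on the face of H-14 (anti to the C13 methylene), to give 35.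

Step 30 (lactonisation onto the tertiary C3 hydroxyl). Acylating a hindered tertiary alcohol may be slow, and the activated acid could epimerise at C15. The fallback is an oxidative lactonisation through a lactol instead of carboxyl activation; it sets out from alcohol 33 and comes back at lactone 35. Dess–Martin periodinane gives the C16 aldehyde F5, which equilibrates with the seven-membered lactol F6 by addition of the nearby C3 hydroxyl. Pr4NRuO4 (cat.) with N-methylmorpholine N-oxide and 4 Å sieves oxidises the lactol and drains the equilibrium to 35.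

Step 32 (epoxide to exocyclic allylic alcohol). The radical opening may give some endocyclic C7=C8 alkene or a reduced product. The fallback is an ionic, base-induced opening instead of the radical one; it sets out from epoxide 36 and comes back at 37. Me3SiOTf/2,6-lutidine at −78 °C followed by DBU (Noyori-type silyl triflate activation, then proton loss from the unhindered methyl group) gives the bis(trimethylsilyl) ether F7, in which the C6 allyl silyl ether, the C7 exocyclic methylene and the silylated 11-OH are present. HF·pyridine in THF then removes both silyl groups to give 37.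

**Further compounds**

F1 | step 28 | 2,4,6-triisopropylbenzenesulfonyl hydrazone of methyl ketone 30 | C/C1=C/C[C@@H](O)[C@](C)(O)[C@H]2O[C@@H](C1)[C@@H]1[C@](C)(O)CC[C@@H](C(C)=NNS(=O)(=O)c3c(C(C)C)cc(C(C)C)cc3C(C)C)[C@@H]12
F2 | step 28 | 3,4,11-triol bearing a C14 1-carboxyvinyl group (2-substituted acrylic acid) | C/C1=C/C[C@@H](O)[C@](C)(O)[C@H]2O[C@@H](C1)[C@@H]1[C@](C)(O)CC[C@@H](C(=C)C(=O)O)[C@@H]12
F3 | step 28 | 4-O-octanoyl derivative of acrylic acid F2 | C/C1=C/C[C@@H](OC(=O)CCCCCCC)[C@](C)(O)[C@H]2O[C@@H](C1)[C@@H]1[C@](C)(O)CC[C@@H](C(=C)C(=O)O)[C@@H]12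
F4 | step 28 | 15-methylene lactone (35 with C15=CH2 in place of 15-H/15-CH3) | C/C1=C/C[C@@H](OC(=O)CCCCCCC)[C@](C)(O3)[C@H]2O[C@@H](C1)[C@@H]1[C@](C)(O)CC[C@@H](C(=C)C3=O)[C@@H]12
F5 | step 30 | C16 aldehyde corresponding to alcohol 33 (15R) | C/C1=C/C[C@@H](OC(=O)CCCCCCC)[C@](C)(O)[C@H]2O[C@@H](C1)[C@@H]1[C@](C)(O)CC[C@@H]([C@@H](C)C=O)[C@@H]12
F6 | step 30 | seven-membered lactol (C16 hemiacetal with O-3, both anomers) | C/C1=C/C[C@@H](OC(=O)CCCCCCC)[C@](C)(O3)[C@H]2O[C@@H](C1)[C@@H]1[C@](C)(O)CC[C@@H]([C@@H](C)C3O)[C@@H]12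
F7 | step 32 | 6,11-bis-O-trimethylsilyl derivative of the target | C=C1C[C@@H]2O[C@H]3[C@H]4[C@@H](CC[C@@](C)(O[Si](C)(C)C)[C@H]42)[C@@H](C)C(=O)O[C@@]3(C)[C@H](OC(=O)CCCCCCC)C[C@@H]1O[Si](C)(C)C
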